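Remark on the chemistry: the SMILES contains no stereocentre, stereogenic axis or stereogenic double bond, so the target is achiral. The request for a single enantiomer is met trivially and the route addresses constitution only.

## Structural features

- The target (13) consists of two pentasubstituted benzene rings joined only through an ester: ring A is a 2,4-dihydroxy-3,6-dimethylbenzoyl group, and ring B is a 2,4-dihydroxy-3-methylbenzoic acid whose C6 carries the CH2–O of that ester.
- Both rings carry the same array: C1 carbonyl, C2 OH, C3 CH3, C4 OH, C5 H, C6 sp3 carbon. They differ only at the C6 substituent (CH3 in ring A, CH2O in ring B).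
- Three groups are fragile. The free ring-B carboxyl sits five atoms from the benzylic ester carbon and can displace the ring-A carboxylate with lactonisation. 2,4-Dihydroxybenzoic acids decarboxylate in hot or strongly acidic media. The central ArCH2–O bond excludes hydrogenolytic protecting groups.
- The real difficulty is the ester between a di-ortho-substituted salicylic acid and a benzylic alcohol with an ortho carboxyl function. Two almost identical resorcinol rings (four phenols, C3 versus C6 methyl groups) must also be told apart without a long protecting-group sequence.
- Feature exploited by the key step: in each ring the C1–C6 bond, with its carbonyl on C1 and its CH3 or CH2O on C6, is the retron of a 2-ynoate. The central C(=O)–O–CH2 unit can therefore tether two ynoates.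
- The C2(OH)–C3(CH3)–C4(OH)–C5(H) segment is identical in rings A and B, so one diene can deliver it to both rings in the same operation.

## Logic of the disconnections

**13 to 12.** The O–allyl bond of the ring-B carboxylate is cut. The free acid next to the benzylic ester must appear last and under near-neutral, non-hydrogenolytic conditions. The gain is small (one masking group), but the forward step must release the acid without lactonisation, decarboxylation or ionisation of the central ArCH2–O bond.

**12 to 6 plus two molecules of 9 (key disconnection).** In each ring the C1–C2 and C5–C6 bonds are cut, four C–C bonds in all, and a CMe2–CH2 bridge is formally added back across C2 and C5. In one sentence: both benzene rings are made in a single twofold Diels–Alder/Alder–Rickert benzannulation of the acyclic diyne diester 6 with two molecules of the one bis(silyloxy)cyclohexadiene 9. Two pentasubstituted arenes with eight correctly placed ring substituents collapse to an 11-carbon open-chain diester and one symmetric diene. No phenol protecting group is needed and the hindered ester already exists. The forward step demands that both alkynes react, that each cycloaddition has the same orientation, and that the esters and the allyl group survive about 140 °C.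

**6 to 4 plus 5.** The acyl C–O bond of the central ester is cut. At this stage the alcohol is an unhindered primary propargylic alcohol and the acid a small alkynoic acid, so the hardest bond of the target becomes a routine esterification. The demand is to avoid nucleophile-induced conjugate addition or isomerisation of the two ynoates.

**4 to 3, then to 1 plus 2.** The O–Si bond is cut, then the C(sp)–C(carboxyl) bond. This traces the ring-B carboxyl carbon and its allyl mask to a chloroformate and the C6–CH2O unit to a protected propargyl alcohol. The demand is clean C-acylation of an acetylide.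

**9 to 8, then to 7.** Two O–Si bonds are cut, then the C2–CH3 bond of the dione. The diene comes from a cheap cyclic 1,3-dione whose gem-dimethyl carbon and neighbouring CH2 become the extruded bridge. The demands are C- rather than O-methylation and complete double enol silylation.

## Other disconnections considered

**Alternative 1:** (the first that comes to mind). The cut is the ester link between two preformed, fully protected arenes. The forward key step would be SN2 O-alkylation of the caesium salt of 2,4-bis(methoxymethoxy)-3,6-dimethylbenzoic acid A1 by prop-2-en-1-yl 6-(bromomethyl)-2,4-bis(methoxymethoxy)-3-methylbenzoate A2, giving the protected diester A3, followed by removal of four acetals and the allyl group.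
- A2 needs functionalisation of the C6 methyl in the presence of the C3 methyl on a ring whose free C5–H is strongly activated, so nuclear halogenation should compete with benzylic halogenation.
- A2 holds a leaving group five atoms from an ester oxygen, so intramolecular O-alkylation (lactonisation) should compete with the intermolecular displacement.
- Two arenes must be built and protected separately, five protecting groups are carried, and the final acetal cleavage needs acid on a decarboxylation-prone product. The chosen plan avoids all of this and is expected to be about half as long.

**Alternative 2:** The cut is the same O–CH2 bond, but made as a dehydrogenative union, since 13 is formally two molecules of 2,4-dihydroxy-3,6-dimethylbenzoic acid A4 minus H2 (presumed biosynthesis: benzylic oxidation of one unit, then ester formation). The forward key step would be an anodic, or carboxylate-directed metal-catalysed, benzylic C–H acyloxylation of A4 by a second molecule of A4.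
- Under anodic oxidation the arene radical cation should lose a proton from the C3 methyl, which is ortho to both oxygens. The C6 methyl is meta to both and ortho to the acceptor, so the wrong methyl would be functionalised.
- A carboxylate-directed C–H metalation would select the C6 methyl, but the metallacycle should collapse by C–O bond formation with its own carboxylate to 5,7-dihydroxy-6-methyl-2-benzofuran-1(3H)-one A5.
- Opening A5 at its alkyl C–O bond with the carboxylate of A4 exchanges one carboxylate for another at the cost of a ring. It is expected to be uphill and to need temperatures at which A4 decarboxylates.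

**Alternative 3:** The cut is the acyl C–O bond together with the C1–C6 bond of ring A (polyketide-type aromatisation). The forward key step would be thermolysis of 6-(3,5-dioxohexan-2-yl)-2,2-dimethyl-4H-1,3-dioxin-4-one A6 in the presence of prop-2-en-1-yl 6-(hydroxymethyl)-2,4-bis(methoxymethoxy)-3-methylbenzoate A7, with ketene transfer to the hydroxyl and aldol aromatisation building ring A on the ester oxygen.
- A7 is a 2-(hydroxymethyl)benzoate ester and should undergo intramolecular transesterification (5-exo-trig) at the temperature needed for ketene release.
- The branched methyl in A6 permits more than one aldol or Claisen closure.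
- Only ring A is addressed, so ring B still needs a separate protected arene synthesis. The chosen plan builds both rings with one reagent in one step.

Key step: step 6

## Steps

Step 1
Reactants: 1 tert-butyldimethyl(prop-2-yn-1-yloxy)silane; 2 prop-2-en-1-yl carbonochloridate (allyl chloroformate)
Product: 3 prop-2-en-1-yl 4-[(tert-butyldimethylsilyl)oxy]but-2-ynoate
Conditions: n-BuLi, THF, –78 °C; then 2, –78 → 0 °C
Reagents that add atoms: none
Why: Deprotonation of the terminal alkyne and C-acylation of the lithium acetylide by a chloroformate is the standard route to 2-ynoates; the silyl ether is inert to the base at –78 °C.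

Step 2
Reactants: 3 prop-2-en-1-yl 4-[(tert-butyldimethylsilyl)oxy]but-2-ynoate
Product: 4 prop-2-en-1-yl 4-hydroxybut-2-ynoate
Conditions: CSA (10 mol %), MeOH, 0 °C → rt
Reagents that add atoms: none
Why: Acid-catalysed methanolysis cleaves a primary TBS ether selectively; the ynoate and the allyl ester should not be touched by catalytic acid at or below room temperature.

Step 3
Reactants: 4 prop-2-en-1-yl 4-hydroxybut-2-ynoate; 5 but-2-ynoic acid
Product: 6 prop-2-en-1-yl 4-(but-2-ynoyloxy)but-2-ynoate
Conditions: DCC, DMAP (5 mol %), CH2Cl2, –20 → 0 °C
Reagents that add atoms: none
Why: Steglich esterification of an unhindered primary propargylic alcohol; the central ester of the target is thus made before either ring exists, where neither hindrance nor lactonisation can interfere. Low temperature and a small DMAP loading limit conjugate addition to the ynoates.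

Step 4
Reactants: 7 5,5-dimethylcyclohexane-1,3-dione (dimedone)
Product: 8 2,5,5-trimethylcyclohexane-1,3-dione
Conditions: MeI, K2CO3, acetone, reflux
Reagents that add atoms: iodomethane, CI
Why: C-Alkylation of the stabilised enolate of a cyclic 1,3-dione with iodomethane; the soft electrophile favours C- over O-methylation, and one equivalent limits double alkylation.

Step 5
Reactants: 8 2,5,5-trimethylcyclohexane-1,3-dione
Product: 9 2,5,5-trimethyl-1,3-bis(trimethylsilyloxy)cyclohexa-1,3-diene
Conditions: TMSOTf (2.3 equiv), Et3N (3 equiv), Et2O, 0 °C → rt; distillation
Reagents that add atoms: trimethylsilyl trifluoromethanesulfonate, C[Si](C)(C)OS(=O)(=O)C(F)(F)F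
Why: Soft enolisation with silyl triflate and tertiary amine: O-silylation of the enol, then O-silylation of the vinylogous ester gives a symmetric 1,3-bis(silyloxy)allyl cation. This cation can lose a proton only from C4 or C6 (equivalent), so one conjugated 1,3-diene is expected.

Step 6
Reactants: 6 prop-2-en-1-yl 4-(but-2-ynoyloxy)but-2-ynoate; 9 2,5,5-trimethyl-1,3-bis(trimethylsilyloxy)cyclohexa-1,3-diene (two molecules enter the product; about 6 equiv used)
Product: 12 prop-2-en-1-yl 6-{[(2,4-dihydroxy-3,6-dimethylbenzoyl)oxy]methyl}-2,4-dihydroxy-3-methylbenzoate, via twofold bicyclo[2.2.2]octadiene cycloadduct 10 (not isolated), via tetrakis(trimethylsilyl) aryl ether 11 (not isolated)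
Conditions: neat in excess 9, sealed tube, Ar, 140–150 °C; then 1 M aq. HCl, THF, rt
Reagents that add atoms: none
Why: Each 2-ynoate of 6 is an electron-poor dienophile for the electron-rich, s-cis-locked diene 9: a concerted but strongly asynchronous normal-demand [4+2] cycloaddition gives a bicyclo[2.2.2]octa-2,5-diene at each alkyne (10), and each bicycle then loses its CMe2–CH2 bridge as isobutylene by retro-Diels–Alder reaction (Alder–Rickert reaction), which is irreversible because a gas leaves and a benzene ring forms (11). The closest known reaction type is this same Diels–Alder/Alder–Rickert benzannulation of β-alkyl 2-ynoate esters, including macrocyclic ynoate lactones, with dimedone-derived 1,3-bis(trimethylsilyloxy)cyclohexa-1,3-dienes at about 140 °C to give 2,4-dioxygenated benzoates; here it is run at both alkynes of one diester. Ring A is closed by bonding diene C1 and C4 to the α- and β-carbons of the but-2-ynoate unit and ring B in the same way at the 4-acyloxybut-2-ynoate unit; in each ring the new bonds are benzoate C1–C2 and C5–C6, and both closures are intermolecular cycloadditions followed by cycloreversion. Regiochemistry is the selectivity that fixes the constitution: diene C4, the unsubstituted terminus with the largest HOMO coefficient (β to the C3 silyloxy group and vinylogously β to the C1 silyloxy group), should bond to the ynoate β-carbon, so that the oxygen-bearing C1 ends up next to the ester carbon, placing OH at C2, CH3 at C3, OH at C4 and H at C5 of both rings. No lasting stereocentre is formed, because the bridgehead centres of 10 are erased on aromatisation. Chemoselectivity rests on electronics: the isolated allyl alkene is not activated toward an electron-rich diene and nothing in the neutral melt attacks the three esters; the γ-acyloxy ynoate should react first and the β-methyl ynoate second, hence the excess of 9 and the temperature. Dilute aqueous acid then hydrolyses the four aryl trimethylsilyl ethers, and excess diene reverts to 8, which is removable by bicarbonate extraction.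

Step 7
Reactants: 12 prop-2-en-1-yl 6-{[(2,4-dihydroxy-3,6-dimethylbenzoyl)oxy]methyl}-2,4-dihydroxy-3-methylbenzoate
Product: 13 6-{[(2,4-dihydroxy-3,6-dimethylbenzoyl)oxy]methyl}-2,4-dihydroxy-3-methylbenzoic acid (target)
Conditions: Pd(PPh3)4 (5 mol %), N-methylaniline (5 equiv), THF, 0 °C → rt; cold 0.5 M aq. HCl work-up
Reagents that add atoms: none
Why: Tsuji–Trost-type deallylation: Pd(0) ionises the allyl ester to a π-allyl complex that is captured by N-methylaniline, releasing the acid under near-neutral conditions at room temperature. The central benzylic ester should not ionise with this catalyst at this temperature, and the weakly basic scavenger keeps the ring-B carboxyl largely protonated, which disfavours displacement at the neighbouring CH2.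

## Compound list

1 | tert-butyldimethyl(prop-2-yn-1-yloxy)silane | C#CCO[Si](C)(C)C(C)(C)C | starting material
2 | prop-2-en-1-yl carbonochloridate (allyl chloroformate) | C=CCOC(=O)Cl | starting material
3 | prop-2-en-1-yl 4-[(tert-butyldimethylsilyl)oxy]but-2-ynoate | C=CCOC(=O)C#CCO[Si](C)(C)C(C)(C)C | intermediate
4 | prop-2-en-1-yl 4-hydroxybut-2-ynoate | C=CCOC(=O)C#CCO | intermediate
5 | but-2-ynoic acid | CC#CC(=O)O | starting material
6 | prop-2-en-1-yl 4-(but-2-ynoyloxy)but-2-ynoate | CC#CC(=O)OCC#CC(=O)OCC=C | intermediate
7 | 5,5-dimethylcyclohexane-1,3-dione (dimedone) | CC1(C)CC(=O)CC(=O)C1 | starting material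
8 | 2,5,5-trimethylcyclohexane-1,3-dione | CC1C(=O)CC(C)(C)CC1=O | intermediate
9 | 2,5,5-trimethyl-1,3-bis(trimethylsilyloxy)cyclohexa-1,3-diene | C[Si](C)(C)OC1=CC(C)(C)CC(O[Si](C)(C)C)=C1C | intermediate
10 | prop-2-en-1-yl 3-({[3,6,8,8-tetramethyl-1,5-bis(trimethylsilyloxy)bicyclo[2.2.2]octa-2,5-dien-2-yl]carbonyloxy}methyl)-6,8,8-trimethyl-1,5-bis(trimethylsilyloxy)bicyclo[2.2.2]octa-2,5-diene-2-carboxylate (mixture of diastereomers, bridgehead centres lost in the next event) | C=CCOC(=O)C1=C(COC(=O)C2=C(C)C3C(O[Si](C)(C)C)=C(C)C2(O[Si](C)(C)C)CC3(C)C)C2C(O[Si](C)(C)C)=C(C)C1(O[Si](C)(C)C)CC2(C)C | intermediate (not isolated)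
11 | prop-2-en-1-yl 6-({[3,6-dimethyl-2,4-bis(trimethylsilyloxy)benzoyl]oxy}methyl)-3-methyl-2,4-bis(trimethylsilyloxy)benzoate | Cc1cc(O[Si](C)(C)C)c(C)c(O[Si](C)(C)C)c1C(=O)OCc1cc(O[Si](C)(C)C)c(C)c(O[Si](C)(C)C)c1C(=O)OCC=C | intermediate (not isolated)
12 | prop-2-en-1-yl 6-{[(2,4-dihydroxy-3,6-dimethylbenzoyl)oxy]methyl}-2,4-dihydroxy-3-methylbenzoate | Cc1cc(O)c(C)c(O)c1C(=O)OCc1cc(O)c(C)c(O)c1C(=O)OCC=C | intermediate
13 | 6-{[(2,4-dihydroxy-3,6-dimethylbenzoyl)oxy]methyl}-2,4-dihydroxy-3-methylbenzoic acid | Cc1cc(O)c(C)c(O)c1C(=O)OCc1cc(O)c(C)c(O)c1C(=O)O | target

## Step count and least certain steps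

Total step count: 7. Longest linear sequence: 5 steps (steps 1, 2, 3, 6, 7); the diene branch (steps 4, 5) joins at step 6.

**Step 6 (key step).** The most likely failure is incomplete twofold conversion. The β-methyl ynoate is the less electrophilic dienophile, and at the temperature it needs, thermal decay of the diene (desilylation, oligomerisation) or slow extrusion from the more congested bicycle may stop the sequence after one ring. The fallback changes the diene and the way the ring becomes aromatic (elimination instead of cycloreversion) and sets out from 6. Ethyl 2-methyl-3-oxobutanoate F1 would be converted with TMSCl/Et3N into ethyl 2-methyl-3-(trimethylsilyloxy)but-2-enoate F2, and then with LDA/TMSCl in THF at –78 °C into 1-ethoxy-2-methyl-1,3-bis(trimethylsilyloxy)buta-1,3-diene F3. Heating 6 with an excess of F3 in toluene at 80–110 °C should give the same orientation (unsubstituted terminus to the ynoate β-carbon). Acidic work-up should then eliminate ethanol and the silyl groups, so the route is rejoined at 12.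

**Step 7.** The most likely failure is intramolecular displacement at the benzylic CH2 by the liberated ortho carboxylate (lactonisation with loss of the ring-A acid) while the acid is present as its ammonium salt. Allyl transfer to a phenol oxygen is a second risk if the scavenger is too slow. The fallback unmasks the acid by acidolysis, in which the carboxyl stays protonated, and sets out from 1. Lithiation and trapping with di-tert-butyl dicarbonate would give tert-butyl 4-[(tert-butyldimethylsilyl)oxy]but-2-ynoate F4. Desilylation as in step 2 would give tert-butyl 4-hydroxybut-2-ynoate F5, and esterification with 5 as in step 3 would give tert-butyl 4-(but-2-ynoyloxy)but-2-ynoate F6. The twofold benzannulation with 9 as in step 6 would give tert-butyl 6-{[(2,4-dihydroxy-3,6-dimethylbenzoyl)oxy]methyl}-2,4-dihydroxy-3-methylbenzoate F7. Brief treatment with TFA in CH2Cl2 at 0 °C should release isobutylene and come back to the route at 13.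

**Step 3.** The most likely failure is nucleophile-induced conjugate addition of the hydroxyl of one molecule to the ynoate of another (oligomerisation), or isomerisation of the but-2-ynoyl unit to an allenoate under DMAP catalysis. The fallback forms the other C–O bond of the ester without a nucleophilic catalyst and sets out from 4. PBr3 in Et2O at 0 °C would give prop-2-en-1-yl 4-bromobut-2-ynoate F8, which would alkylate the caesium salt of 5 (Cs2CO3, DMF, 0 °C) to come back at 6.

**Step 5.** The most likely failure is incomplete second silylation, or hydrolytic loss of a silyl group during isolation of the moisture-sensitive diene. The fallback replaces soft enolisation by kinetic lithium enolate trapping and sets out from 8. TMSCl/Et3N would give 2,5,5-trimethyl-3-(trimethylsilyloxy)cyclohex-2-en-1-one F9, which with LDA and then TMSCl in THF at –78 °C should be deprotonated at C6 and silylated to come back at 9, used without chromatography.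

## Further compounds

F1 | step 6 | ethyl 2-methyl-3-oxobutanoate (purchased, racemic) | CCOC(=O)C(C)C(C)=O
F2 | step 6 | ethyl 2-methyl-3-(trimethylsilyloxy)but-2-enoate (E/Z mixture) | CCOC(=O)C(C)=C(C)O[Si](C)(C)C
F3 | step 6 | 1-ethoxy-2-methyl-1,3-bis(trimethylsilyloxy)buta-1,3-diene (E/Z mixture at C1=C2) | CCOC(O[Si](C)(C)C)=C(C)C(=C)O[Si](C)(C)C
F4 | step 7 | tert-butyl 4-[(tert-butyldimethylsilyl)oxy]but-2-ynoate | CC(C)(C)OC(=O)C#CCO[Si](C)(C)C(C)(C)C
F5 | step 7 | tert-butyl 4-hydroxybut-2-ynoate | CC(C)(C)OC(=O)C#CCO
F6 | step 7 | tert-butyl 4-(but-2-ynoyloxy)but-2-ynoate | CC#CC(=O)OCC#CC(=O)OC(C)(C)C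
F7 | step 7 | tert-butyl 6-{[(2,4-dihydroxy-3,6-dimethylbenzoyl)oxy]methyl}-2,4-dihydroxy-3-methylbenzoate | Cc1cc(O)c(C)c(O)c1C(=O)OCc1cc(O)c(C)c(O)c1C(=O)OC(C)(C)C
F8 | step 3 | prop-2-en-1-yl 4-bromobut-2-ynoate | C=CCOC(=O)C#CCBr
F9 | step 5 | 2,5,5-trimethyl-3-(trimethylsilyloxy)cyclohex-2-en-1-one | CC1=C(O[Si](C)(C)C)CC(C)(C)CC1=O
A1 | alternative 1 | 2,4-bis(methoxymethoxy)-3,6-dimethylbenzoic acid | Cc1cc(OCOC)c(C)c(OCOC)c1C(=O)O
A2 | alternative 1 | prop-2-en-1-yl 6-(bromomethyl)-2,4-bis(methoxymethoxy)-3-methylbenzoate | C=CCOC(=O)c1c(CBr)cc(OCOC)c(C)c1OCOC
A3 | alternative 1 | prop-2-en-1-yl 6-({[2,4-bis(methoxymethoxy)-3,6-dimethylbenzoyl]oxy}methyl)-2,4-bis(methoxymethoxy)-3-methylbenzoate | Cc1cc(OCOC)c(C)c(OCOC)c1C(=O)OCc1cc(OCOC)c(C)c(OCOC)c1C(=O)OCC=C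
A4 | alternative 2 | 2,4-dihydroxy-3,6-dimethylbenzoic acid | Cc1cc(O)c(C)c(O)c1C(=O)O
A5 | alternative 2 | 5,7-dihydroxy-6-methyl-2-benzofuran-1(3H)-one | Cc1c(O)cc2COC(=O)c2c1O
A6 | alternative 3 | 6-(3,5-dioxohexan-2-yl)-2,2-dimethyl-4H-1,3-dioxin-4-one (racemic) | CC(C1=CC(=O)OC(C)(C)O1)C(=O)CC(C)=O
A7 | alternative 3 | prop-2-en-1-yl 6-(hydroxymethyl)-2,4-bis(methoxymethoxy)-3-methylbenzoate | C=CCOC(=O)c1c(CO)cc(OCOC)c(C)c1OCOC
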